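## The problem

CNP0300193.1 (37) is a heliangolide-type germacranolide. A ten-membered carbocycle carries a Z-4,5-alkene and a trans-1,10-epoxide and is trans-fused at C6–C7 to an α-methylene-γ-butyrolactone; C3 bears a free allylic hydroxyl and C8 an isovalerate. The first difficulty is the ten-membered ring itself: end-to-end closure is costly, and the ring must hold two trisubstituted alkenes of opposite geometry (Z at C4–C5, E at C1–C10 before epoxidation). Six stereocentres are required (1R,3R,6R,7R,8R,10R). C6 can come from the chiral pool and can direct C7 (trans fusion); C7 can direct C8; the ring conformation can direct the epoxide face. C3 lies across the Z-alkene from all of them and needs reagent control. The α-methylene lactone (Michael acceptor), the trisubstituted epoxide (acid-triggered transannular attack by C4–C5) and the C8 ester will not survive rough treatment and must appear late. The enabling feature is that C7 is the β-carbon of the lactone that runs from C12 to the C6 oxygen, while its neighbour C8 carries oxygen. C8 can therefore serve as an acyl-anion equivalent (a nitronate) that attacks C7 of a C6-substituted butenolide anti to the C6 substituent, forming the C7–C8 bond, the ring and the trans fusion in one operation.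

## Retrosynthesis

**Epoxide and silyl ether last.** The C1–O/C10–O bonds and the O–Si bond of 37 are cut first, leading through silyl ether 36 to triene 35. The epoxide is the most acid-sensitive group and is made by epoxidation of the only electron-rich alkene. The C3 silyl ether stays on during that step because a free allylic hydroxyl would steer the peracid to C4–C5.

**Ester and exocyclic methylene.** The isovalerate C–O bond (35 to alcohol 34) and then C11=C13 (34 via 33 to lactone 29) are removed. The methylene is made by enolate Mannich chemistry. During that step C8–OH is masked as a triethylsilyl ether: a free alkoxide could translactonise to the 12,8-olide, and an isovalerate would be a second enolisable ester.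

**C8 oxygen from nitrogen.** Silyl ether 29 goes back through carbinol 28 and ketone 27 to nitro compound 25. This makes C8 a carbon that can be nucleophilic, which no oxygenated C8 can be, at the price of a Nef reaction and a hydride reduction that must set 8R.

**C7–C8, the ring closure.** Cutting C7–C8 of 25 opens the ten-membered ring to nitro butenolide 24. Against a cut at C3–C4 or C1–C10, this one forms the ring, the C7 stereocentre and the lactone fusion together. The precursor is an open chain with only two stereocentres (C3, C6). The forward reaction must close the ring faster than the chain oligomerises or C6 epimerises.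

**Nitro group and butenolide introduced late.** 24 comes from iodide 23, alcohol 22 and PMB ether 21. The butenolide 21 comes from saturated lactone 18 by selenoxide elimination. Nitro is installed last because neither divalent chromium nor amide bases tolerate it. The butenolide is unveiled only after the C3 centre is in place, because C6 is not acidic in the saturated lactone.

**C3–C4 by alkenyl–aldehyde coupling.** Silyl ether 18 goes back through carbinol 17, enone 16 and the epimeric carbinols 15 to alkenyl iodide 7 and aldehyde 14. The coupling tolerates the lactone and keeps the Z geometry. C6 cannot direct C3, so C3 is set by oxidation and catalyst-controlled reduction.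

**The two building blocks.** Iodide 7 comes from aldehyde 2 and the ylide derived from 3, and 2 from hydroxy lactone 1, which supplies C6. Aldehyde 14 comes from alcohol 13, made from alkyne 9 (from 3-butyn-1-ol 8) and ethylene oxide 10 by carboalumination, which fixes the E-alkene.

## Roads not taken

**Alternative 1:** The cut is at both allylic C–O bonds (C3–O and C6–O). In the forward sense singlet oxygen (tetraphenylporphyrin, light) would add across C3 and C6 of the ring (3Z,5Z)-diene A1 to give the 3,6-endoperoxide A2. O–O reduction and lactonisation of the C6 oxygen onto the C12 ester would then finish 37.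
- Merits: one reagent delivers both oxygens to the same face, which is the relationship the target has, and leaves the Z-4,5-alkene. C3 needs no protecting group and the end game is two operations.
- Weak points: A1 is already the complete ten-membered ring with epoxide, ester and acrylate, so the ring closure is left unsolved. A Z,Z-1,3-diene in a medium ring is twisted out of the s-cis planarity the cycloaddition needs. The ene reaction at C15 and base-induced rearrangement of the peroxide compete.
- Comparison: in end-game length and in setting C3 and C6 together this road is better. The chosen plan spends five steps on C3 (steps 6 to 9 and 22). It sets against this a defined answer to the ring closure and independent, reliable sources for C6 and C3.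

**Alternative 2:** The cuts are at C7–C11 and C8–C11. The rhodium carbenoid formed with Rh2(OAc)4 from the allylic diazomalonate A3 would add to the E-C7–C8 alkene and give the cyclopropane-fused lactone A4. Isovalerate would then open the cyclopropane at C8 with inversion.
- Merits: C6 relays stereospecifically to C7 and C8 through alkene geometry and invertive opening. The ester arrives as the nucleophile, and the malonate carbon allows a methylenation without strong base. In C8 control and in the methylenation this road is better than the chosen plan, which needs a ketone reduction and a protect–deprotect pair (steps 16, 17, 19).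
- Weak points: a carboxylate is a poor nucleophile for homoconjugate opening at a secondary cyclopropane carbon, and attack at C7 competes. The ten-membered ring is still open in A4 and must be closed at C3–C5 late, next to the α-methylene lactone, with C3 set by the ring.
- Comparison: the chosen plan sets against it a ring closure that is done early, on a robust substrate, and that also creates C7.

**Alternative 3:** The cuts are at C2–C3 and C6–C10, with the ring made later by fragmentation. Triethylamine in trifluoroethanol would release an oxyallyl cation from the α-chloro ketone A5. Its (4+3) addition to the furan would give the oxygen-bridged ketone A6, and a Grob fragmentation of C6–C10 would expand it to the ten-membered ring.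
- Merits: furan (4+3) cycloadditions are dependable, and the ring arises by ring expansion with the alkene geometry set by the fragmentation. In this respect the road is clearly better than any end-to-end closure, including the chosen one.
- Weak points: one bridging oxygen has to serve both C3 and C6, so a second oxygen must be introduced later with control. C6 is quaternary in A6 and must become CH–O. The C8 oxygen, the lactone and the methylene still require many redox steps.
- Comparison: the chosen plan sets against it a precursor in which every oxygen of the target is already on its carbon, and a shorter path after ring formation.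

Key step: step 14

Assumption: germacrane numbering is used for all intermediates (ring C1–C10, lactone C11–C13, C14 on C10, C15 on C4); CIP descriptors at C6 and C7 change with the substituents while the spatial arrangement stays that of the target.

## Route

Step 1
Reactants: 1 (S)-5-(hydroxymethyl)dihydrofuran-2(3H)-one
Product: 2 (S)-5-oxotetrahydrofuran-2-carbaldehyde
Conditions: Dess–Martin periodinane, CH2Cl2, 0 °C → rt; filtered, used at once
Reagents that add atoms: none
Why: Dess–Martin oxidation under neutral, water-free conditions, chosen because the α-acyloxy aldehyde hydrates and epimerises easily; C6 comes unchanged from the chiral pool.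

Step 2
Reactants: 2 (S)-5-oxotetrahydrofuran-2-carbaldehyde; 3 ethyltriphenylphosphonium bromide
Product: 7 (S)-5-[(Z)-2-iodoprop-1-en-1-yl]dihydrofuran-2(3H)-one, via ethylidenetriphenylphosphorane 4 (not isolated), via (1-iodoethyl)triphenylphosphonium iodide 5 (not isolated), via (1-iodoethylidene)triphenylphosphorane 6 (not isolated)
Conditions: 3, n-BuLi, THF, 0 °C → rt; I2, −78 °C; NaN(SiMe3)2, −20 °C; then 2, −78 °C → rt
Reagents that add atoms: iodine, II
Why: Stork–Zhao olefination; the α-iodo ylide gives the (Z)-2-iodoalkene (iodine cis to C6) under kinetic control, and its low basicity at −78 °C should spare the α-stereocentre of 2.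

Step 3
Reactants: 8 3-butyn-1-ol
Product: 9 1-[(but-3-yn-1-yloxy)methyl]-4-methoxybenzene
Conditions: 4-methoxybenzyl chloride, NaH, Bu4NI (cat.), THF/DMF, 0 °C → rt
Reagents that add atoms: 4-methoxybenzyl chloride, COc1ccc(CCl)cc1
Why: Williamson etherification; the PMB ether survives AlMe3, CrCl2 and amide bases and is orthogonal to the later silyl ethers.

Step 4
Reactants: 9 1-[(but-3-yn-1-yloxy)methyl]-4-methoxybenzene; 10 ethylene oxide
Product: 13 (E)-6-[(4-methoxybenzyl)oxy]-4-methylhex-3-en-1-ol, via alkenyldimethylalane 11 (not isolated), via lithium alkenylalanate 12 (not isolated)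
Conditions: AlMe3, Cp2ZrCl2 (cat.), CH2Cl2, 0 °C → rt; exchange to hexane/THF; n-BuLi, −78 °C; ethylene oxide, −78 → 0 °C
Reagents that add atoms: trimethylaluminium, C[Al](C)C
Why: Negishi carboalumination adds methyl and aluminium syn with the metal at the terminus, which fixes the E-1(10) geometry; the ate complex opens ethylene oxide with retention at the sp2 carbon and supplies C2–C3.

Step 5
Reactants: 13 (E)-6-[(4-methoxybenzyl)oxy]-4-methylhex-3-en-1-ol
Product: 14 (E)-6-[(4-methoxybenzyl)oxy]-4-methylhex-3-enal
Conditions: Dess–Martin periodinane, NaHCO3, CH2Cl2, 0 °C; used crude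
Reagents that add atoms: none
Why: Buffered Dess–Martin oxidation should give the β,γ-unsaturated aldehyde without moving the alkene into conjugation, provided it is used directly.

Step 6
Reactants: 7 (S)-5-[(Z)-2-iodoprop-1-en-1-yl]dihydrofuran-2(3H)-one; 14 (E)-6-[(4-methoxybenzyl)oxy]-4-methylhex-3-enal
Product: 15 (5S)-5-[(1Z,5E)-3-hydroxy-8-[(4-methoxybenzyl)oxy]-2,6-dimethylocta-1,5-dien-1-yl]dihydrofuran-2(3H)-one (both C3 epimers)
Conditions: CrCl2, NiCl2 (cat.), DMSO, rt
Reagents that add atoms: none
Why: Nozaki–Hiyama–Kishi coupling; the alkenylchromium reagent forms with retention of the Z geometry and adds to the aldehyde only, leaving the lactone; remote C6 is not expected to direct C3, so both epimers go on to step 7.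

Step 7
Reactants: 15 (5S)-5-[(1Z,5E)-3-hydroxy-8-[(4-methoxybenzyl)oxy]-2,6-dimethylocta-1,5-dien-1-yl]dihydrofuran-2(3H)-one
Product: 16 (S)-5-[(1Z,5E)-8-[(4-methoxybenzyl)oxy]-2,6-dimethyl-3-oxoocta-1,5-dien-1-yl]dihydrofuran-2(3H)-one
Conditions: Dess–Martin periodinane, NaHCO3, CH2Cl2, 0 °C
Reagents that add atoms: none
Why: Dess–Martin oxidation merges both C3 epimers into one enone under non-basic conditions that should leave the Z-enone and the skipped 1(10)-alkene in place.

Step 8
Reactants: 16 (S)-5-[(1Z,5E)-8-[(4-methoxybenzyl)oxy]-2,6-dimethyl-3-oxoocta-1,5-dien-1-yl]dihydrofuran-2(3H)-one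
Product: 17 (S)-5-[(1Z,3R,5E)-3-hydroxy-8-[(4-methoxybenzyl)oxy]-2,6-dimethylocta-1,5-dien-1-yl]dihydrofuran-2(3H)-one
Conditions: (S)-2-methyl-CBS-oxazaborolidine, catecholborane, toluene, −78 °C
Reagents that add atoms: none
Why: Corey–Bakshi–Shibata reduction; the α-methylalkenyl group is the large and the CH2 group the small substituent, so the (S)-catalyst should give the 3R carbinol by reagent control; catecholborane at −78 °C spares lactone and alkenes.

Step 9
Reactants: 17 (S)-5-[(1Z,3R,5E)-3-hydroxy-8-[(4-methoxybenzyl)oxy]-2,6-dimethylocta-1,5-dien-1-yl]dihydrofuran-2(3H)-one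
Product: 18 (S)-5-[(1Z,3R,5E)-3-(tert-butyldimethylsilyloxy)-8-[(4-methoxybenzyl)oxy]-2,6-dimethylocta-1,5-dien-1-yl]dihydrofuran-2(3H)-one
Conditions: TBSOTf, 2,6-lutidine, CH2Cl2, −78 → 0 °C
Reagents that add atoms: tert-butyldimethylsilyl trifluoromethanesulfonate, CC(C)(C)[Si](C)(C)OS(=O)(=O)C(F)(F)F
Why: Silylation of the secondary allylic alcohol; the TBS ether keeps the C3 oxygen from adding to the butenolide and from directing the later epoxidation.

Step 10
Reactants: 18 (S)-5-[(1Z,3R,5E)-3-(tert-butyldimethylsilyloxy)-8-[(4-methoxybenzyl)oxy]-2,6-dimethylocta-1,5-dien-1-yl]dihydrofuran-2(3H)-one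
Product: 21 (S)-5-[(1Z,3R,5E)-3-(tert-butyldimethylsilyloxy)-8-[(4-methoxybenzyl)oxy]-2,6-dimethylocta-1,5-dien-1-yl]furan-2(5H)-one, via lithium enolate 19 (not isolated), via phenylselanyl lactone 20 (not isolated)
Conditions: LiN(SiMe3)2, THF, −78 °C; PhSeBr, −78 °C; then pyridine, 30% H2O2, 0 °C → rt
Reagents that add atoms: none
Why: α-Selenenylation of the lactone enolate and selenoxide syn-elimination, which can run only toward C7 and so gives the butenolide; C6 is not acidic in 18, and pyridine buffering suppresses alkene epoxidation by perseleninic acid.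

Step 11
Reactants: 21 (S)-5-[(1Z,3R,5E)-3-(tert-butyldimethylsilyloxy)-8-[(4-methoxybenzyl)oxy]-2,6-dimethylocta-1,5-dien-1-yl]furan-2(5H)-one
Product: 22 (S)-5-[(1Z,3R,5E)-3-(tert-butyldimethylsilyloxy)-8-hydroxy-2,6-dimethylocta-1,5-dien-1-yl]furan-2(5H)-one
Conditions: DDQ, CH2Cl2/pH 7 buffer, 0 °C → rt
Reagents that add atoms: none
Why: Oxidative cleavage of the PMB ether through its benzylic oxocarbenium ion; silyl ether, butenolide and isolated alkenes are inert in the buffered medium.

Step 12
Reactants: 22 (S)-5-[(1Z,3R,5E)-3-(tert-butyldimethylsilyloxy)-8-hydroxy-2,6-dimethylocta-1,5-dien-1-yl]furan-2(5H)-one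
Product: 23 (S)-5-[(1Z,3R,5E)-3-(tert-butyldimethylsilyloxy)-8-iodo-2,6-dimethylocta-1,5-dien-1-yl]furan-2(5H)-one
Conditions: I2, PPh3, imidazole, CH2Cl2, 0 °C
Reagents that add atoms: iodine, II
Why: Appel-type iodination by SN2 displacement of the alkoxyphosphonium ion; imidazole is too weak a base to deprotonate C6 of the butenolide.

Step 13
Reactants: 23 (S)-5-[(1Z,3R,5E)-3-(tert-butyldimethylsilyloxy)-8-iodo-2,6-dimethylocta-1,5-dien-1-yl]furan-2(5H)-one
Product: 24 (S)-5-[(1Z,3R,5E)-3-(tert-butyldimethylsilyloxy)-2,6-dimethyl-8-nitroocta-1,5-dien-1-yl]furan-2(5H)-one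
Conditions: AgNO2, Et2O, 0 °C → rt, dark
Reagents that add atoms: silver nitrite, [Ag+].[O-]N=O
Why: Victor Meyer reaction; silver-assisted SN2 displacement of the primary iodide by nitrite nitrogen under neutral conditions, so nitroalkane and butenolide do not react with each other before step 14.

Step 14
Reactants: 24 (S)-5-[(1Z,3R,5E)-3-(tert-butyldimethylsilyloxy)-2,6-dimethyl-8-nitroocta-1,5-dien-1-yl]furan-2(5H)-one
Product: 25 (3R,6R,7R,8R)-3-(tert-butyldimethylsilyloxy)-8-nitrogermacra-1(10)E,4Z-dien-12,6-olide (ten-membered ring trans-fused to the saturated lactone; the C8 epimer serves equally)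
Conditions: DBU (0.3 equiv), MeCN (0.001 M), 0 °C → rt; AcOH quench
Reagents that add atoms: none
Why: Proposed new method: DBU deprotonates the nitroalkane, the nitronate carbon C8 adds to the butenolide β-carbon C7, and the lactone enolate is protonated; every stage is reversible, so the system can settle in the most stable adduct. The closest known reaction is the intermolecular amine-base Michael addition of nitroalkanes to 5-substituted furan-2(5H)-ones, which gives 4,5-trans lactones; its use as an end-to-end closure of a ten-membered carbocycle is new. The ring closes in the 10-exo-trig mode (C7 inside the new ring, C11 outside), and the Z-4,5-alkene, the E-1(10)-alkene and the flat butenolide leave few freely rotating ring bonds, which lowers the entropic cost. C7 is controlled by C6: C8 must arrive on the butenolide face opposite the C5 substituent, which is the trans fusion (H6 and H7 anti); this is the kinetic preference of 5-substituted butenolides and is expected to be the more stable fusion as well, so equilibration works in the same direction. C8 forms without control and can epimerise through its nitronate, which is harmless because C8 becomes sp2 in step 15. The step needs ring closure to beat oligomerisation and deprotonation at C6 (γ to the lactone carbonyl and allylic); high dilution, substoichiometric base, low temperature and the higher acidity of the nitroalkane are relied on for this.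

Step 15
Reactants: 25 (3R,6R,7R,8R)-3-(tert-butyldimethylsilyloxy)-8-nitrogermacra-1(10)E,4Z-dien-12,6-olide
Product: 27 (3R,6R,7S)-3-(tert-butyldimethylsilyloxy)-8-oxogermacra-1(10)E,4Z-dien-12,6-olide, via lithium nitronate 26 (not isolated)
Conditions: LiN(SiMe3)2, THF, −78 °C; then TiCl3, NH4OAc, H2O/THF (pH about 6), 0 °C → rt
Reagents that add atoms: water, O
Why: Reductive Nef reaction; TiCl3 reduces the nitronate to the imine, which hydrolyses at pH 6 to the ketone; the buffer spares the TBS ether and keeps base away from the β-acyloxy ketone, which is reduced without delay.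

Step 16
Reactants: 27 (3R,6R,7S)-3-(tert-butyldimethylsilyloxy)-8-oxogermacra-1(10)E,4Z-dien-12,6-olide
Product: 28 (3R,6R,7R,8R)-3-(tert-butyldimethylsilyloxy)-8-hydroxygermacra-1(10)E,4Z-dien-12,6-olide
Conditions: LiBH(s-Bu)3, THF, −78 °C; aq. NH4Cl
Reagents that add atoms: none
Why: Substrate-controlled hydride addition; by the Felkin–Anh model (C6 large, C11 medium, H small) the bulky hydride should attack anti to the C6–C7 bond and past H7, placing the hydroxyl cis to C11 (8R); the lactone is not reduced at −78 °C.

Step 17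
Reactants: 28 (3R,6R,7R,8R)-3-(tert-butyldimethylsilyloxy)-8-hydroxygermacra-1(10)E,4Z-dien-12,6-olide
Product: 29 (3R,6R,7S,8R)-3-(tert-butyldimethylsilyloxy)-8-(triethylsilyloxy)germacra-1(10)E,4Z-dien-12,6-olide
Conditions: Et3SiOTf, 2,6-lutidine, CH2Cl2, −78 °C
Reagents that add atoms: triethylsilyl trifluoromethanesulfonate, CC[Si](CC)(CC)OS(=O)(=O)C(F)(F)F
Why: Silylation; the TES ether masks C8–OH during the enolate step (a free alkoxide could translactonise) and is labile enough to be removed alone in step 19.

Step 18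
Reactants: 29 (3R,6R,7S,8R)-3-(tert-butyldimethylsilyloxy)-8-(triethylsilyloxy)germacra-1(10)E,4Z-dien-12,6-olide
Product: 33 (3R,6R,7S,8R)-3-(tert-butyldimethylsilyloxy)-8-(triethylsilyloxy)germacra-1(10)E,4Z,11(13)-trien-12,6-olide, via lithium enolate 30 (not isolated), via Mannich base 31 (not isolated), via trimethylammonium iodide 32 (not isolated)
Conditions: LiN(i-Pr)2, THF, −78 °C; CH2=NMe2+ I−, −78 → 0 °C; MeI, THF, rt; NaHCO3 (aq), CH2Cl2, rt
Reagents that add atoms: N,N-dimethylmethyleneiminium iodide (Eschenmoser's salt), C=[N+](C)C.[I-]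
Why: Mannich reaction of the lactone enolate, N-methylation and E1cB loss of trimethylamine give the α-methylene lactone; the lactone is the only enolisable carbonyl in 29.

Step 19
Reactants: 33 (3R,6R,7S,8R)-3-(tert-butyldimethylsilyloxy)-8-(triethylsilyloxy)germacra-1(10)E,4Z,11(13)-trien-12,6-olide
Product: 34 (3R,6R,7R,8R)-3-(tert-butyldimethylsilyloxy)-8-hydroxygermacra-1(10)E,4Z,11(13)-trien-12,6-olide
Conditions: PPTS (cat.), EtOH, 0 °C → rt
Reagents that add atoms: none
Why: Acid-catalysed ethanolysis cleaves the secondary TES ether much faster than the hindered allylic TBS ether, and the mild acid leaves the α-methylene lactone alone.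

Step 20
Reactants: 34 (3R,6R,7R,8R)-3-(tert-butyldimethylsilyloxy)-8-hydroxygermacra-1(10)E,4Z,11(13)-trien-12,6-olide
Product: 35 (3R,6R,7R,8R)-3-(tert-butyldimethylsilyloxy)-8-(3-methylbutanoyloxy)germacra-1(10)E,4Z,11(13)-trien-12,6-olide
Conditions: isovaleric anhydride, DMAP (cat.), pyridine, CH2Cl2, 0 °C → rt
Reagents that add atoms: 3-methylbutanoic anhydride, CC(C)CC(=O)OC(=O)CC(C)C
Why: DMAP-catalysed acylation of the secondary alcohol with retention at C8; no stereocentre is touched.

Step 21
Reactants: 35 (3R,6R,7R,8R)-3-(tert-butyldimethylsilyloxy)-8-(3-methylbutanoyloxy)germacra-1(10)E,4Z,11(13)-trien-12,6-olide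
Product: 36 (1R,3R,6R,7R,8R,10R)-3-(tert-butyldimethylsilyloxy)-1,10-epoxy-8-(3-methylbutanoyloxy)germacra-4Z,11(13)-dien-12,6-olide
Conditions: mCPBA, NaHCO3, CH2Cl2, 0 °C
Reagents that add atoms: 3-chloroperoxybenzoic acid, OOC(=O)c1cccc(Cl)c1
Why: Prilezhaev epoxidation; the 1(10)-alkene is the only electron-rich, unhindered alkene (C4–C5 is flanked by two allylic C–O bonds and the silyl ether, C11–C13 is conjugated), and attack on its outer face in the ten-membered ring is expected to give the trans 1R,10R epoxide stereospecifically from the E-alkene.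

Step 22
Reactants: 36 (1R,3R,6R,7R,8R,10R)-3-(tert-butyldimethylsilyloxy)-1,10-epoxy-8-(3-methylbutanoyloxy)germacra-4Z,11(13)-dien-12,6-olide
Product: 37 (1R,3R,6R,7R,8R,10R)-1,10-epoxy-3-hydroxy-8-(3-methylbutanoyloxy)germacra-4Z,11(13)-dien-12,6-olide (CNP0300193.1)
Conditions: Bu4NF, AcOH (1:1), THF, 0 °C → rt
Reagents that add atoms: none
Why: Fluoride cleavage of the silyl ether, buffered with acetic acid so that neither the epoxide (acid) nor the α-methylene lactone and the ester (base) is attacked.

## Compound list

1 | (S)-5-(hydroxymethyl)dihydrofuran-2(3H)-one | OC[C@H]1OC(=O)CC1 | starting material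
2 | (S)-5-oxotetrahydrofuran-2-carbaldehyde | O=C[C@H]1OC(=O)CC1 | intermediate
3 | ethyltriphenylphosphonium bromide | CC[P+](c1ccccc1)(c1ccccc1)c1ccccc1.[Br-] | starting material
4 | ethylidenetriphenylphosphorane (not isolated) | CC=P(c1ccccc1)(c1ccccc1)c1ccccc1 | intermediate
5 | (1-iodoethyl)triphenylphosphonium iodide (not isolated) | CC(I)[P+](c1ccccc1)(c1ccccc1)c1ccccc1.[I-] | intermediate
6 | (1-iodoethylidene)triphenylphosphorane (not isolated) | CC(I)=P(c1ccccc1)(c1ccccc1)c1ccccc1 | intermediate
7 | (S)-5-[(Z)-2-iodoprop-1-en-1-yl]dihydrofuran-2(3H)-one | I/C(C)=C\[C@H]1OC(=O)CC1 | intermediate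
8 | 3-butyn-1-ol | C#CCCO | starting material
9 | 1-[(but-3-yn-1-yloxy)methyl]-4-methoxybenzene | C#CCCOCc1ccc(OC)cc1 | intermediate
10 | ethylene oxide | C1CO1 | starting material
11 | [(E)-4-[(4-methoxybenzyl)oxy]-2-methylbut-1-en-1-yl]dimethylalane (not isolated) | C[Al](C)/C=C(\C)CCOCc1ccc(OC)cc1 | intermediate
12 | lithium butyl[(E)-4-[(4-methoxybenzyl)oxy]-2-methylbut-1-en-1-yl]dimethylalanate (not isolated) | [Li+].CCCC[Al-](C)(C)/C=C(\C)CCOCc1ccc(OC)cc1 | intermediate
13 | (E)-6-[(4-methoxybenzyl)oxy]-4-methylhex-3-en-1-ol | OCC/C=C(\C)CCOCc1ccc(OC)cc1 | intermediate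
14 | (E)-6-[(4-methoxybenzyl)oxy]-4-methylhex-3-enal | O=CC/C=C(\C)CCOCc1ccc(OC)cc1 | intermediate
15 | (5S)-5-[(1Z,5E)-3-hydroxy-8-[(4-methoxybenzyl)oxy]-2,6-dimethylocta-1,5-dien-1-yl]dihydrofuran-2(3H)-one, both C3 epimers | OC(C/C=C(\C)CCOCc1ccc(OC)cc1)/C(C)=C\[C@H]1OC(=O)CC1 | intermediate
16 | (S)-5-[(1Z,5E)-8-[(4-methoxybenzyl)oxy]-2,6-dimethyl-3-oxoocta-1,5-dien-1-yl]dihydrofuran-2(3H)-one | O=C(C/C=C(\C)CCOCc1ccc(OC)cc1)/C(C)=C\[C@H]1OC(=O)CC1 | intermediate
17 | (S)-5-[(1Z,3R,5E)-3-hydroxy-8-[(4-methoxybenzyl)oxy]-2,6-dimethylocta-1,5-dien-1-yl]dihydrofuran-2(3H)-one | O[C@H](C/C=C(\C)CCOCc1ccc(OC)cc1)/C(C)=C\[C@H]1OC(=O)CC1 | intermediate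
18 | (S)-5-[(1Z,3R,5E)-3-(tert-butyldimethylsilyloxy)-8-[(4-methoxybenzyl)oxy]-2,6-dimethylocta-1,5-dien-1-yl]dihydrofuran-2(3H)-one | CC(C)(C)[Si](C)(C)O[C@H](C/C=C(\C)CCOCc1ccc(OC)cc1)/C(C)=C\[C@H]1OC(=O)CC1 | intermediate
19 | lithium enolate of 18 (not isolated) | CC(C)(C)[Si](C)(C)O[C@H](C/C=C(\C)CCOCc1ccc(OC)cc1)/C(C)=C\[C@H]1OC([O-])=CC1.[Li+] | intermediate
20 | 3-(phenylselanyl) derivative of 18, C11 epimers (not isolated) | CC(C)(C)[Si](C)(C)O[C@H](C/C=C(\C)CCOCc1ccc(OC)cc1)/C(C)=C\[C@H]1OC(=O)C([Se]c2ccccc2)C1 | intermediate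
21 | (S)-5-[(1Z,3R,5E)-3-(tert-butyldimethylsilyloxy)-8-[(4-methoxybenzyl)oxy]-2,6-dimethylocta-1,5-dien-1-yl]furan-2(5H)-one | CC(C)(C)[Si](C)(C)O[C@H](C/C=C(\C)CCOCc1ccc(OC)cc1)/C(C)=C\[C@H]1OC(=O)C=C1 | intermediate
22 | (S)-5-[(1Z,3R,5E)-3-(tert-butyldimethylsilyloxy)-8-hydroxy-2,6-dimethylocta-1,5-dien-1-yl]furan-2(5H)-one | CC(C)(C)[Si](C)(C)O[C@H](C/C=C(\C)CCO)/C(C)=C\[C@H]1OC(=O)C=C1 | intermediate
23 | (S)-5-[(1Z,3R,5E)-3-(tert-butyldimethylsilyloxy)-8-iodo-2,6-dimethylocta-1,5-dien-1-yl]furan-2(5H)-one | CC(C)(C)[Si](C)(C)O[C@H](C/C=C(\C)CCI)/C(C)=C\[C@H]1OC(=O)C=C1 | intermediate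
24 | (S)-5-[(1Z,3R,5E)-3-(tert-butyldimethylsilyloxy)-2,6-dimethyl-8-nitroocta-1,5-dien-1-yl]furan-2(5H)-one | [O-][N+](=O)CC/C(C)=C/C[C@@H](O[Si](C)(C)C(C)(C)C)/C(C)=C\[C@H]1OC(=O)C=C1 | intermediate
25 | (3R,6R,7R,8R)-3-(tert-butyldimethylsilyloxy)-8-nitrogermacra-1(10)E,4Z-dien-12,6-olide (8R drawn; C8 epimer serves equally) | C1C(=O)O[C@@H]2/C=C(/C)[C@H](O[Si](C)(C)C(C)(C)C)C/C=C(\C)C[C@@H]([N+](=O)[O-])[C@@H]12 | intermediate
26 | lithium nitronate of 25 (not isolated) | C1C(=O)O[C@@H]2/C=C(/C)[C@H](O[Si](C)(C)C(C)(C)C)C/C=C(\C)CC(=[N+]([O-])[O-])[C@@H]12.[Li+] | intermediate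
27 | (3R,6R,7S)-3-(tert-butyldimethylsilyloxy)-8-oxogermacra-1(10)E,4Z-dien-12,6-olide | C1C(=O)O[C@@H]2/C=C(/C)[C@H](O[Si](C)(C)C(C)(C)C)C/C=C(\C)CC(=O)[C@@H]12 | intermediate
28 | (3R,6R,7R,8R)-3-(tert-butyldimethylsilyloxy)-8-hydroxygermacra-1(10)E,4Z-dien-12,6-olide | C1C(=O)O[C@@H]2/C=C(/C)[C@H](O[Si](C)(C)C(C)(C)C)C/C=C(\C)C[C@@H](O)[C@@H]12 | intermediate
29 | (3R,6R,7S,8R)-3-(tert-butyldimethylsilyloxy)-8-(triethylsilyloxy)germacra-1(10)E,4Z-dien-12,6-olide | C1C(=O)O[C@@H]2/C=C(/C)[C@H](O[Si](C)(C)C(C)(C)C)C/C=C(\C)C[C@@H](O[Si](CC)(CC)CC)[C@@H]12 | intermediate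
30 | lithium enolate of 29 (not isolated) | C1=C([O-])O[C@@H]2/C=C(/C)[C@H](O[Si](C)(C)C(C)(C)C)C/C=C(\C)C[C@@H](O[Si](CC)(CC)CC)[C@@H]12.[Li+] | intermediate
31 | 11-(dimethylaminomethyl) derivative of 29, C11 epimers (not isolated) | CN(C)CC1C(=O)O[C@@H]2/C=C(/C)[C@H](O[Si](C)(C)C(C)(C)C)C/C=C(\C)C[C@@H](O[Si](CC)(CC)CC)[C@@H]12 | intermediate
32 | trimethylammonium iodide from 31 (not isolated) | C[N+](C)(C)CC1C(=O)O[C@@H]2/C=C(/C)[C@H](O[Si](C)(C)C(C)(C)C)C/C=C(\C)C[C@@H](O[Si](CC)(CC)CC)[C@@H]12.[I-] | intermediate
33 | (3R,6R,7S,8R)-3-(tert-butyldimethylsilyloxy)-8-(triethylsilyloxy)germacra-1(10)E,4Z,11(13)-trien-12,6-olide | C=C1C(=O)O[C@@H]2/C=C(/C)[C@H](O[Si](C)(C)C(C)(C)C)C/C=C(\C)C[C@@H](O[Si](CC)(CC)CC)[C@@H]12 | intermediate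
34 | (3R,6R,7R,8R)-3-(tert-butyldimethylsilyloxy)-8-hydroxygermacra-1(10)E,4Z,11(13)-trien-12,6-olide | C=C1C(=O)O[C@@H]2/C=C(/C)[C@H](O[Si](C)(C)C(C)(C)C)C/C=C(\C)C[C@@H](O)[C@@H]12 | intermediate
35 | (3R,6R,7R,8R)-3-(tert-butyldimethylsilyloxy)-8-(3-methylbutanoyloxy)germacra-1(10)E,4Z,11(13)-trien-12,6-olide | C=C1C(=O)O[C@@H]2/C=C(/C)[C@H](O[Si](C)(C)C(C)(C)C)C/C=C(\C)C[C@@H](OC(=O)CC(C)C)[C@@H]12 | intermediate
36 | (1R,3R,6R,7R,8R,10R)-3-(tert-butyldimethylsilyloxy)-1,10-epoxy-8-(3-methylbutanoyloxy)germacra-4Z,11(13)-dien-12,6-olide | C=C1C(=O)O[C@@H]2/C=C(/C)[C@H](O[Si](C)(C)C(C)(C)C)C[C@H]3O[C@]3(C)C[C@@H](OC(=O)CC(C)C)[C@@H]12 | intermediate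
37 | (1R,3R,6R,7R,8R,10R)-1,10-epoxy-3-hydroxy-8-(3-methylbutanoyloxy)germacra-4Z,11(13)-dien-12,6-olide (CNP0300193.1) | C=C1C(=O)O[C@@H]2/C=C(/C)[C@H](O)C[C@H]3O[C@]3(C)C[C@@H](OC(=O)CC(C)C)[C@@H]12 | target

## Step count and least certain steps

Total: 22 steps. Longest linear sequence: 20 steps (3-butyn-1-ol 8 through steps 3 to 5 and 6 to 22); the branch from lactone 1 is 19 steps.

**Step 14 (key step).** The ring closure may be too slow. Oligomerisation, or deprotonation at C6 followed by epimerisation or double-bond migration of the butenolide, would then take over; the equilibrium may also lie on the open-chain side because of ring strain.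
Fallback, known chemistry, setting out from 7 and 14 and coming back at 29: the order of the two unions is reversed. C7–C8 is made by the known intermolecular nitro-Michael addition, and the ring is closed at C3–C4 by an intramolecular Nozaki–Hiyama–Kishi reaction, a known ten-membered ring closure.
- Lactone 7 is dehydrogenated as in step 10, through the 3-phenylselanyl lactone F1, to (S)-5-[(Z)-2-iodoprop-1-en-1-yl]furan-2(5H)-one F2.
- Aldehyde 14 is protected as the dimethyl acetal F3 (HC(OMe)3, PPTS, MeOH). The operations of steps 11 to 13 take it through the acetal alcohol F4 and the acetal iodide F5 to the nitro acetal F6.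
- DBU in MeCN at ordinary concentration should join F6 and F2, anti to the C5 substituent, to the 4,5-trans nitro lactone F7.
- Reductive Nef reaction as in step 15 should give the ketone F8, LiBH(s-Bu)3 the 8R carbinol F9, and Et3SiOTf the triethylsilyl ether F10.
- Mild acetal hydrolysis (PPTS, wet acetone) frees the aldehyde F11. It is cyclised with CrCl2/NiCl2 in DMSO at high dilution, if needed with a chiral oxazoline–sulfonamide ligand on chromium to favour 3R, to the ring carbinol F12.
- Silylation of F12 as in step 9 gives 29.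

**Step 2.** The basic ylide may epimerise the α-acyloxy aldehyde, and the Z selectivity of the iodo-olefination may be incomplete.
Fallback, setting out from 2 and coming back at 7: the halide is built in stages. CBr4/PPh3 in CH2Cl2 (neutral) converts 2 into (S)-5-(2,2-dibromovinyl)dihydrofuran-2(3H)-one F13. Negishi coupling with MeZnCl under zerovalent palladium catalysis (Pd(P(t-Bu)3)2) replaces the bromine trans to C6 and gives the (Z)-bromoalkene F14. Copper-catalysed halogen exchange (CuI, NaI, N,N′-dimethylethylenediamine, dioxane, 110 °C) then gives 7.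

**Step 15.** Forming the nitronate with a strong base may reopen the ring by retro-Michael reaction. Once the ketone exists, enolisation toward C7 may epimerise the ring fusion or expel the lactone carboxylate from C6.
Fallback, setting out from 25 and coming back at 27: the nitro group is reduced without a nitronate stage to the oxime F15 (SnCl2, PhSH, Et3N, MeCN). The oxime is cleaved under buffer (TiCl3, NH4OAc, aqueous THF) to 27, which is reduced at once.

**Step 16.** Facial selectivity may be poor or reversed, because the ring conformation rather than the open-chain Felkin–Anh model may decide which carbonyl face is exposed.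
Fallback, setting out from 27 and coming back at 28: substrate control is replaced by reagent control, using (S)-2-methyl-CBS-oxazaborolidine and catecholborane (C7 side large, C9 side small, 8R expected). No new compound arises (F0).

**Step 21.** The peracid may attack the wrong face of the 1(10)-alkene, or acid may trigger transannular opening of the new epoxide by the 4,5-alkene.
Fallback, setting out from 35 and coming back at 36: Shi epoxidation with the D-fructose-derived ketone and Oxone at buffered pH, where the catalyst rather than the ring chooses the face; the spiro transition-state model predicts the R,R epoxide for an E-trisubstituted alkene. No new compound arises (F0).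

## Further compounds

F1 | step 14 | 3-(phenylselanyl) derivative of 7 | I/C(C)=C\[C@H]1OC(=O)C([Se]c2ccccc2)C1
F2 | step 14 | (S)-5-[(Z)-2-iodoprop-1-en-1-yl]furan-2(5H)-one | I/C(C)=C\[C@H]1OC(=O)C=C1
F3 | step 14 | (E)-1-[[(6,6-dimethoxy-3-methylhex-3-en-1-yl)oxy]methyl]-4-methoxybenzene | COC(OC)C/C=C(\C)CCOCc1ccc(OC)cc1
F4 | step 14 | (E)-6,6-dimethoxy-3-methylhex-3-en-1-ol | COC(OC)C/C=C(\C)CCO
F5 | step 14 | (E)-6-iodo-1,1-dimethoxy-4-methylhex-3-ene | COC(OC)C/C=C(\C)CCI
F6 | step 14 | (E)-1,1-dimethoxy-4-methyl-6-nitrohex-3-ene | COC(OC)C/C=C(\C)CC[N+](=O)[O-]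
F7 | step 14 | 4,5-trans nitro lactone: 5-[(Z)-2-iodoprop-1-enyl]-4-[(E)-6,6-dimethoxy-3-methyl-1-nitrohex-3-enyl]dihydrofuran-2(3H)-one, C8 epimers | O=C1O[C@H](/C=C(/C)I)[C@H](C1)C(C/C(C)=C/CC(OC)OC)[N+](=O)[O-]
F8 | step 14 | ketone from F7 (C8 carbonyl) | O=C1O[C@H](/C=C(/C)I)[C@H](C1)C(=O)C/C(C)=C/CC(OC)OC
F9 | step 14 | 8R carbinol from F8 | O=C1O[C@H](/C=C(/C)I)[C@H](C1)[C@H](O)C/C(C)=C/CC(OC)OC
F10 | step 14 | triethylsilyl ether of F9 | O=C1O[C@H](/C=C(/C)I)[C@H](C1)[C@H](O[Si](CC)(CC)CC)C/C(C)=C/CC(OC)OC
F11 | step 14 | C3 aldehyde from F10 | O=C1O[C@H](/C=C(/C)I)[C@H](C1)[C@H](O[Si](CC)(CC)CC)C/C(C)=C/CC=O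
F12 | step 14 | 3-hydroxy-8-(triethylsilyloxy)germacra-1(10)E,4Z-dien-12,6-olide, 3R, ring stereochemistry as in 29 | C1C(=O)O[C@@H]2/C=C(/C)[C@H](O)C/C=C(\C)C[C@@H](O[Si](CC)(CC)CC)[C@@H]12
F13 | step 2 | (S)-5-(2,2-dibromovinyl)dihydrofuran-2(3H)-one | BrC(Br)=C[C@H]1OC(=O)CC1
F14 | step 2 | (S)-5-[(Z)-2-bromoprop-1-en-1-yl]dihydrofuran-2(3H)-one | Br/C(C)=C\[C@H]1OC(=O)CC1
F15 | step 15 | 8-oxime of 27 | C1C(=O)O[C@@H]2/C=C(/C)[C@H](O[Si](C)(C)C(C)(C)C)C/C=C(\C)CC(=NO)[C@@H]12
F0 | step 16 | none | none
F0 | step 21 | none | none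
A1 | alternative 1 | ring (3Z,5Z)-diene with 1,10-epoxide, C8 isovalerate and C7 methyl acrylate | COC(=O)C(=C)[C@H]1/C=C\C(C)=C/C[C@H]2O[C@]2(C)C[C@H]1OC(=O)CC(C)C
A2 | alternative 1 | 3,6-endoperoxide of the ten-membered ring | COC(=O)C(=C)[C@H]1[C@@H]2OO[C@@H](C(C)=C2)C[C@H]3O[C@]3(C)C[C@H]1OC(=O)CC(C)C
A3 | alternative 2 | C6 allylic diazomalonate (2-trimethylsilylethyl ester) with E-7,8-alkene | C[Si](C)(C)CCOC(=O)C(=[N+]=[N-])C(=O)O[C@H](COCc1ccc(OC)cc1)/C=C/C/C(C)=C/CCO[Si](C)(C)C(C)(C)C
A4 | alternative 2 | 3-oxabicyclo[3.1.0]hexan-2-one with ester on C11, C5 arm on C6 and C9 arm on C8 | C[Si](C)(C)CCOC(=O)[C@]12C(=O)O[C@H](COCc3ccc(OC)cc3)[C@H]1[C@@H]2C/C(C)=C/CCO[Si](C)(C)C(C)(C)C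
A5 | alternative 3 | tertiary α-chloro methyl ketone tethered to a 4-methylfuran (either C10 epimer) | CC(=O)C(C)(Cl)C[C@@H](O[Si](C)(C)C(C)(C)C)[C@@H](CC(=O)OC(C)(C)C)c1cc(C)co1
A6 | alternative 3 | cyclopenta-fused 8-oxabicyclo[3.2.1]oct-6-en-3-one | O=C1C[C@H]2O[C@@]3(C=C2C)[C@H](CC(=O)OC(C)(C)C)[C@H](O[Si](C)(C)C(C)(C)C)C[C@]13C
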